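**The count.** The 3 questions below reduce to one count on two flasks that differ in precatalyst loading.

| setting | epsilon | alpha | west | south-west |
|---|---|---|---|---|
| starting material | 0.013 M | 0.040 M | 0.020 M | 0.020 M |
| second substrate | 2 equiv | 2 equiv | 2.00 equiv | 2.00 equiv |
| precatalyst | 0.05 mol% | 0.05 mol% | 0.05 mol% | 0.012 mol% |
| temperature | 40 °C | 40 °C | 40 °C | 40 °C |
| remark | run made earlier | run made earlier |  |  |
| time |  |  | 40 h | 40 h |

| run | time / h | target / % | starting material / % |
|---|---|---|---|
| epsilon | 4.00 | 0.4 | 99.6 |
| epsilon | 8.00 | 2.0 | 98.2 |
| epsilon | 10.0 | 1.7 | 97.7 |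
| epsilon | 15.0 | 3.7 | 95.7 |
| alpha | 1.00 | 0 | 100.0 |
| alpha | 2.50 | 0.4 | 100.5 |
| alpha | 6.00 | 1.5 | 98.1 |
| alpha | 15.0 | 8.2 | 91.8 |

(standard deviation of a reading: 0.5 percentage points)

- which one finishes higher in amount of target, in percent of the starting material charged ("neither" within 2 percentage points) (west / south-west / neither)
- amount of target at the end, in percent of the starting material charged, west
- amount of target at the end, in percent of the starting material charged, south-west

- steps under discussion: second substrate + free enzyme <-> complex B; free enzyme -> unfolded enzyme; starting material + free enzyme <-> complex A; complex A -> free enzyme + target; precatalyst -> free enzyme; complex B -> free enzyme + second product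

**Turned round.** We count turnovers: target formed per precatalyst charged, both as fractions of the starting material charged. Suppose west and south-west hold the same count. Their gap is then that count times the difference in loading, so "neither" needs fewer than 52.6 turnovers. South-west draws level with west at 4.17 times west's count. The epsilon reading at 15.0 h already stands at 74.0 turnovers, above that limit.

**Our reckoning.** Interpolating the epsilon and alpha readings to west's concentration gives 97.3 turnovers at 15.0 h. Between the last two alpha readings, target grows as time to the power 1.85, a value that carries their scatter. Carried to 40 h with that power, taken over from alpha, this gives 600 turnovers, our turnover number for west at the end, about ten times the limit. Taking that count for both flasks, which share 0.020 M of starting material, and multiplying by the loadings, we expect 30.0% in west and 7.20% in south-west.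

**The forecast.** It names west, with 15% (9% to 24%) for west and 4% (2% to 7%) for south-west: “Running that to 40 h gives about 15%”. Our west figure lies above its range.

**The result.** West gives 28.6% and south-west 7.52%, so west finishes higher, and the forecast's west figure is 14 percentage points low. That is 571 turnovers in west, against our 600, and 627 in south-west.

    second substrate + free enzyme ⇌ complex B (K = 13.0 M⁻¹, k = 3.67 × 10⁵ M⁻¹ h⁻¹, Ea = 53.0 kJ mol⁻¹, ΔH = −45.0 kJ mol⁻¹)
    free enzyme → unfolded enzyme (k = 6.65 × 10⁻⁴ h⁻¹, Ea = 227 kJ mol⁻¹)
    starting material + free enzyme ⇌ complex A (K = 21.6 M⁻¹, k = 1.58 × 10⁵ M⁻¹ h⁻¹, Ea = 53.0 kJ mol⁻¹, ΔH = −1.00 kJ mol⁻¹)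
    complex A → free enzyme + target (k = 171 h⁻¹, Ea = 85.0 kJ mol⁻¹)
    precatalyst → free enzyme (k = 0.0320 h⁻¹, Ea = 94.0 kJ mol⁻¹)
    complex B → free enzyme + second product (k = 52.7 h⁻¹, Ea = 95.0 kJ mol⁻¹)
    (constants at 40 °C)

**The neighbour.** The neighbour flask is west with 0.2 mol% of precatalyst. Our count times that loading gives 120%, more than the charge holds. The neighbour flask gives 77.7% of target, or 388 turnovers, fewer than in west, with 22% of the starting material still unbound.

All runs were generated by integration on assumed constants; the scatter is artificial.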